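Its constants stand for no real mixture.

In a one-step world Z would simply become E with no fork to reckon, but here the way branches, so I followed one molecule instead: Z goes to X, X goes on to Q or falls to G, Q drains to D or passes to and fro with L, L goes on to E, and E can bind a further Z into Z.E.

| setting | gamma | epsilon | beta |
|---|---|---|---|
| Z | 0.060 M | 0.060 M | 0.060 M |
| remark | one stirred flow tank at steady state, fed with the mixture as stated, mean residence time 20.0 h | everything together in a closed stirred flask, run for 4.0 h | a single well-mixed tank run continuously and read at steady state, 4.0 h in it on average |
| time |  | 4.0 h |  |

1. the set-up with the highest share of E in all that became E or G or D or Z.E, at the outlet or at the end ("none" if the first two lie within 2 percentage points) (gamma / epsilon / beta / none)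
2. share of E in all that became E or G or D or Z.E, at the outlet or at the end, gamma
3. share of E in all that became E or G or D or Z.E, at the outlet or at the end, epsilon
4. share of E in all that became E or G or D or Z.E, at the outlet or at the end, beta

- a species is counted by the Z in it: one Z.E counts as two
- the stated concentrations are those of everything mixed, before any reaction; amounts are the same in each set-up
- run time (epsilon): 4.0 h

    Q → D (k1 = 2.8 × 10⁻⁴ s⁻¹)
    X → Q (k2 = 0.020 s⁻¹)
    Z + E → Z.E (k3 = 0.0076 L mol⁻¹ s⁻¹)
    L → E (k4 = 5.7 × 10⁻⁴ s⁻¹)
    X → G (k5 = 9.4 × 10⁻⁴ s⁻¹)
    Q ⇌ L (K6 = 1.7, k6 = 5.9 × 10⁻⁴ s⁻¹)
    Z → X (k7 = 0.0014 s⁻¹)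

The fastest rung was X, which lasted 47.8 s, shorter than the 11.9 min of Z or a stay on Q or L, so I read its fork as a plain ratio: 95.5 % went on to Q. Slower than Z came the pair Q and L, each stay lasting 19.2 min and 18.2 min; from Q the chance of reaching L was 67.8 %, from L the chance of reaching E was 62.2 %, and summing the returns gave 56.7 %. Multiplied, the forks gave 54.2 %, the E-chance, the chance that one Z passing into X ends as E, a branching ratio in the usual term.

The last rung I set was the binding of E, 36.5 min at the full charge of Z, longer than the life of Z, so for the closed flask epsilon I expected a share just under the E-chance. In a tank Z stands at about its life divided by the residence time, 4.96 % of the charge in beta and 0.992 % in gamma. E there either binds or flows out, and the residence time cancels from the odds, which become the life of Z over the binding time, 0.326. So 75.4 % of E survives, each bound E adds a second Z to the count, and I committed to 36.1 % for both tanks, with epsilon best.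

The forecast named epsilon, with 37.2 % for gamma, 52.7 % for epsilon and 36.4 % for beta, holding that “in either tank E always meets some residual Z”, and it set gamma above beta where I had them equal.

The run gave epsilon as best.

Epsilon read 52.8 %, which is 1.4 percentage points under the E-chance, while gamma read 37.2 % and beta 36.3 %. With the binding of Z and E given no rate, beta stood 2.1 points under epsilon instead of 17 points. With the passing of X into G struck out, the E-chance loses its first fork, and scaling epsilon's reading by that change gave 55.2 %, where that flask read 55.2 %.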